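The side chain is cut at C3–C4 (chain numbered from the OCH2 carbon as C1). The key step exploits the fact that the only stereocentre, the acetoxy-bearing carbon C4, is bonded directly to the methyl-substituted sp2 carbon C3 of the acyclic E-configured C2=C3 alkene. One nickel-catalysed reductive coupling joins an (E)-alkenyl bromide (C1–C3) with a racemic 1-chloroalkyl acetate (C4–C8) and sets C4 as R with the acetate already in place, both chloride enantiomers converging through a planar radical. The precursors are a silyl-protected (E)-3-bromobut-2-enol and the acetyl chloride adduct of 4-methylpent-3-enal. The 5-methylcoumarin (benzene-fused pyranone) is made separately and attached last at O4–C1 by Mitsunobu reaction.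

Key step: step 7

Assumption: the sense of induction of a bis(oxazoline)–nickel catalyst cannot be predicted with confidence for a 1-chloroalkyl acetate. The ligand enantiomer needed in step 7 would be assigned on a model pair.

Step 1
Reactants: 1 ethyl but-2-ynoate
Product: 3 ethyl (E)-3-(trimethylstannyl)but-2-enoate, via alkenylcuprate adduct 2 (not isolated)
Conditions: Me3SnSnMe3, MeLi, THF, −20 °C; CuSPh, −20 °C; then 1 and MeOH (1.7 equiv), −100 to −78 °C; aq NH4Cl
Reagents that add atoms: hexamethylditin, C[Sn](C)(C)[Sn](C)(C)C
Why: Stannylcupration of an ynoate: the stannylcuprate adds tin and copper syn across the triple bond with tin at C3, and methanol protonates alkenylcuprate 2 at low temperature before it can equilibrate through the allenoate, so the kinetic E ester (tin trans to the ester group) should be formed.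

Step 2
Reactants: 3 ethyl (E)-3-(trimethylstannyl)but-2-enoate
Product: 4 (E)-3-(trimethylstannyl)but-2-en-1-ol
Conditions: i-Bu2AlH (2.3 equiv), CH2Cl2, −78 to 0 °C; aq potassium sodium tartrate
Reagents that add atoms: none
Why: Ester reduction with i-Bu2AlH (1,2-reduction of an enoate to the allylic alcohol) should leave the alkenyl–tin bond and the alkene geometry untouched.

Step 3
Reactants: 4 (E)-3-(trimethylstannyl)but-2-en-1-ol
Product: 5 tert-butyldimethyl{[(E)-3-(trimethylstannyl)but-2-en-1-yl]oxy}silane
Conditions: TBSCl, imidazole, CH2Cl2, 0 °C to rt
Reagents that add atoms: tert-butyldimethylsilyl chloride, CC(C)(C)[Si](C)(C)Cl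
Why: Imidazole-promoted silylation of a primary alcohol masks the hydroxyl, which the 1-chloroalkyl acetate of step 7 would otherwise alkylate; a silyl ether is chosen because, unlike an allyl coumarinyl ether, it is not ionised by low-valent nickel, and it keeps the later bromide from being too volatile.

Step 4
Reactants: 5 tert-butyldimethyl{[(E)-3-(trimethylstannyl)but-2-en-1-yl]oxy}silane
Product: 6 {[(E)-3-bromobut-2-en-1-yl]oxy}(tert-butyl)dimethylsilane
Conditions: Br2 (1.0 equiv), CH2Cl2, −78 °C; aq Na2S2O3
Reagents that add atoms: bromine, BrBr
Why: Electrophilic ipso bromodestannylation of an alkenylstannane proceeds with retention of configuration, so bromine should end up trans to the CH2OTBS group (E).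

Step 5
Reactants: 7 4-methylpent-3-en-1-ol
Product: 8 4-methylpent-3-enal
Conditions: Dess–Martin periodinane (1.2 equiv), NaHCO3, CH2Cl2, 0 °C; filtered cold through a short pad and used at once as a dry CH2Cl2 solution
Reagents that add atoms: none
Why: Dess–Martin oxidation of a primary alcohol under bicarbonate buffering is close to neutral, so the β,γ-alkene should not migrate into conjugation with the new aldehyde if the product is kept cold and not stored.

Step 6
Reactants: 8 4-methylpent-3-enal, 9 acetyl chloride
Product: 10 rac-1-chloro-4-methylpent-3-en-1-yl acetate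
Conditions: ZnCl2 (2 mol%), CH2Cl2, −20 to 0 °C; volatiles removed cold, used at once under exclusion of moisture
Reagents that add atoms: none
Why: Lewis-acid-catalysed addition of an acyl chloride across an aldehyde carbonyl gives the 1-chloroalkyl ester with full atom economy; the new carbon centre is deliberately racemic because step 7 is stereoconvergent.

Step 7
Reactants: 6 {[(E)-3-bromobut-2-en-1-yl]oxy}(tert-butyl)dimethylsilane, 10 rac-1-chloro-4-methylpent-3-en-1-yl acetate (1.3 equiv)
Product: 11 (R,E)-1-[(tert-butyldimethylsilyl)oxy]-3,7-dimethylocta-2,6-dien-4-yl acetate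
Conditions: NiBr2·glyme (10 mol%), cis-fused 2,2'-(cyclopropane-1,1-diyl)bis(3a,8a-dihydro-8H-indeno[1,2-d]oxazole) (12 mol%, used as whichever enantiomer delivers (R)-11), Mn powder (3 equiv), NaI (0.5 equiv), DMA, 0 °C
Reagents that add atoms: none
Why: Proposed new method: zerovalent nickel carrying the chiral bis(oxazoline) should add oxidatively to the sp2 C–Br bond of 6 with retention of the E geometry, while a monovalent nickel species abstracts chlorine from racemic 10 to give a planar, oxygen-stabilised α-acetoxyalkyl radical that has lost the configuration of the chloride; capture of this radical by the alkenylnickel and reductive elimination from trivalent nickel form the C3–C4 bond, and Mn returns the catalyst to its low-valent state. The closest known reaction types are the nickel-catalysed enantioconvergent coupling of racemic 1-haloalkyl esters with organozinc reagents and the nickel-catalysed asymmetric reductive alkenylation of racemic secondary benzylic chlorides with alkenyl bromides. No ring is closed. The R configuration at C4 is set by the chiral ligand on nickel during radical capture and reductive elimination (catalyst control), so both enantiomers of 10 converge on one product, and the acetate carbonyl offers nickel a second binding point of the kind that supports selectivity in the related ester couplings. The step needs cross-selectivity over homocoupling and enantioselectivity; the first is secured by the different activation modes of the two halides (two-electron oxidative addition at sp2 C–Br, halogen-atom abstraction at the acyloxy-activated sp3 C–Cl), the second by the ligand. The homoallylic radical should not be diverted, since its 3-exo closure onto the prenyl alkene is reversible and the open α-acetoxy radical is the more stable form, and the hindered allylic acetate of the product should ionise only slowly at 0 °C.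

Step 8
Reactants: 11 (R,E)-1-[(tert-butyldimethylsilyl)oxy]-3,7-dimethylocta-2,6-dien-4-yl acetate
Product: 12 (R,E)-1-hydroxy-3,7-dimethylocta-2,6-dien-4-yl acetate
Conditions: HF·pyridine, pyridine, THF, 0 °C to rt
Reagents that add atoms: none
Why: Fluoride-mediated cleavage of the silyl ether under buffered, mildly acidic conditions should spare the allylic acetate, which also cannot migrate to O1 across the E alkene; the enantiomeric purity would be checked at this stage by chiral HPLC.

Step 9
Reactants: 13 1-(2-hydroxy-6-methylphenyl)ethan-1-one, 14 diethyl carbonate (excess)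
Product: 16 4-hydroxy-5-methylcoumarin, via β-keto ester 15 (not isolated)
Conditions: NaH (3 equiv), toluene, 110 °C; then aq HCl
Reagents that add atoms: none
Why: Claisen condensation of the methyl ketone enolate with diethyl carbonate gives β-keto ester 15, whose phenoxide closes the pyranone by lactonisation (6-exo-trig acyl substitution), the stable salt of the 4-hydroxycoumarin driving the sequence.

Step 10
Reactants: 12 (R,E)-1-hydroxy-3,7-dimethylocta-2,6-dien-4-yl acetate, 16 4-hydroxy-5-methylcoumarin
Product: 17 (R,E)-3,7-dimethyl-1-[(5-methyl-2-oxo-2H-chromen-4-yl)oxy]octa-2,6-dien-4-yl acetate (target)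
Conditions: PPh3, DIAD, THF, 0 °C to rt
Reagents that add atoms: none
Why: Mitsunobu etherification: the acidic 4-hydroxyl of the coumarin (a vinylogous carboxylic acid) displaces the oxyphosphonium of the primary allylic alcohol by SN2 attack at C1 under neutral conditions, so the acetate, the R centre at C4 and the E alkene are not touched; any 2-alkoxychromone or C3-allyl isomer would be removed by chromatography.

Compound list
1 | ethyl but-2-ynoate | CC#CC(=O)OCC | starting material
2 | lithium [(Z)-1-ethoxy-1-oxo-3-(trimethylstannyl)but-2-en-2-yl](phenylthio)cuprate (alkenylcuprate adduct) | [Li+].CCOC(=O)/C([Cu-]Sc1ccccc1)=C(\C)[Sn](C)(C)C | intermediate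
3 | ethyl (E)-3-(trimethylstannyl)but-2-enoate | C/C([Sn](C)(C)C)=C\C(=O)OCC | intermediate
4 | (E)-3-(trimethylstannyl)but-2-en-1-ol | C/C([Sn](C)(C)C)=C\CO | intermediate
5 | tert-butyldimethyl{[(E)-3-(trimethylstannyl)but-2-en-1-yl]oxy}silane | C/C([Sn](C)(C)C)=C\CO[Si](C)(C)C(C)(C)C | intermediate
6 | {[(E)-3-bromobut-2-en-1-yl]oxy}(tert-butyl)dimethylsilane | C/C(Br)=C\CO[Si](C)(C)C(C)(C)C | intermediate
7 | 4-methylpent-3-en-1-ol | CC(C)=CCCO | starting material
8 | 4-methylpent-3-enal | CC(C)=CCC=O | intermediate
9 | acetyl chloride | CC(Cl)=O | starting material
10 | rac-1-chloro-4-methylpent-3-en-1-yl acetate | CC(=O)OC(Cl)CC=C(C)C | intermediate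
11 | (R,E)-1-[(tert-butyldimethylsilyl)oxy]-3,7-dimethylocta-2,6-dien-4-yl acetate | CC(=O)O[C@H](CC=C(C)C)/C(C)=C/CO[Si](C)(C)C(C)(C)C | intermediate
12 | (R,E)-1-hydroxy-3,7-dimethylocta-2,6-dien-4-yl acetate | CC(=O)O[C@H](CC=C(C)C)/C(C)=C/CO | intermediate
13 | 1-(2-hydroxy-6-methylphenyl)ethan-1-one (2'-hydroxy-6'-methylacetophenone) | CC(=O)c1c(C)cccc1O | starting material
14 | diethyl carbonate | CCOC(=O)OCC | starting material
15 | ethyl 3-(2-hydroxy-6-methylphenyl)-3-oxopropanoate | CCOC(=O)CC(=O)c1c(C)cccc1O | intermediate
16 | 4-hydroxy-5-methylcoumarin | Cc1cccc2oc(=O)cc(O)c12 | intermediate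
17 | (R,E)-3,7-dimethyl-1-[(5-methyl-2-oxo-2H-chromen-4-yl)oxy]octa-2,6-dien-4-yl acetate | CC(=O)O[C@H](CC=C(C)C)/C(C)=C/COc1cc(=O)oc2cccc(C)c12 | target

Total step count: 10
Longest linear sequence: 7 steps (steps 1, 2, 3, 4, 7, 8 and 10, from ethyl but-2-ynoate)

Steps most likely to fail

Step 7 (proposed method). Three things may go wrong:
- Oxidative addition of the hindered, α-methyl-substituted alkenyl bromide may be slow, so that reduction or homocoupling of the chloride wins.
- Facial discrimination in the radical capture may be poor.
- Low-valent nickel may ionise the allylic acetate of the product.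

The fallback uses known chemistry only, sets out from bromide 6 and aldehyde 8, and returns to the route at 11. Bromine–lithium exchange of 6 with t-BuLi (Et2O, −78 °C) would give [(Z)-4-(tert-butyldimethylsilyloxy)but-2-en-2-yl]lithium F1 with retention of geometry. Addition of this to 8 should give racemic (E)-1-[(tert-butyldimethylsilyl)oxy]-3,7-dimethylocta-2,6-dien-4-ol F2. Buffered Dess–Martin oxidation would give (E)-1-[(tert-butyldimethylsilyl)oxy]-3,7-dimethylocta-2,6-dien-4-one F3. Corey–Bakshi–Shibata reduction with the (S)-2-methyl-oxazaborolidine and catecholborane (toluene, −78 °C), the branched alkenyl group acting as the large substituent, should give (R,E)-1-[(tert-butyldimethylsilyl)oxy]-3,7-dimethylocta-2,6-dien-4-ol F4. Acetylation (Ac2O, pyridine, DMAP) then gives 11.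

Step 6. Adventitious HCl may add to the trisubstituted alkene, the alkene may migrate into conjugation before the acyl chloride adds, and the moisture-sensitive adduct may hydrolyse on handling. The fallback sets out from aldehyde 8 and returns at 11. It drops the Lewis acid and changes the electrophile class: acetyl bromide should add across the aldehyde carbonyl without added catalyst (CH2Cl2, −20 °C) to give rac-1-bromo-4-methylpent-3-en-1-yl acetate F5. This is the halide class used in the known nickel couplings of 1-haloalkyl esters, and it would be taken into the coupling of step 7 in place of 10.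

Step 10. The ambident coumarin anion may be alkylated at the wrong site (the lactone oxygen, giving a 2-alkoxychromone, or C3), helped by the peri methyl group that crowds O4, and SN2' attack on the allylic oxyphosphonium is possible. The fallback sets out from alcohol 12 and coumarin 16 and returns at 17. An Appel reaction (CBr4, PPh3, CH2Cl2, 0 °C) would convert 12 into (R,E)-1-bromo-3,7-dimethylocta-2,6-dien-4-yl acetate F6. O-Alkylation of the potassium salt of 16 with this bromide (K2CO3, acetone or DMF, rt) is a plain SN2 etherification in place of the redox condensation.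

Further compounds
F1 | step 7 | [(Z)-4-(tert-butyldimethylsilyloxy)but-2-en-2-yl]lithium | [Li]/C(C)=C/CO[Si](C)(C)C(C)(C)C
F2 | step 7 | rac-(E)-1-[(tert-butyldimethylsilyl)oxy]-3,7-dimethylocta-2,6-dien-4-ol | CC(C)=CCC(O)/C(C)=C/CO[Si](C)(C)C(C)(C)C
F3 | step 7 | (E)-1-[(tert-butyldimethylsilyl)oxy]-3,7-dimethylocta-2,6-dien-4-one | CC(C)=CCC(=O)/C(C)=C/CO[Si](C)(C)C(C)(C)C
F4 | step 7 | (R,E)-1-[(tert-butyldimethylsilyl)oxy]-3,7-dimethylocta-2,6-dien-4-ol | O[C@H](CC=C(C)C)/C(C)=C/CO[Si](C)(C)C(C)(C)C
F5 | step 6 | rac-1-bromo-4-methylpent-3-en-1-yl acetate | CC(=O)OC(Br)CC=C(C)C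
F6 | step 10 | (R,E)-1-bromo-3,7-dimethylocta-2,6-dien-4-yl acetate | CC(=O)O[C@H](CC=C(C)C)/C(C)=C/CBr
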